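(The earlier runs and the new flask come from a simulation on assumed constants; scatter was added.)

Amounts first: cedar and maple each hold 0.10 M of E and 0.10 mM of J, and the west run held the same J with 0.15 M of E.

| setting | west | cedar | maple |
|---|---|---|---|
| E | 0.15 M | 0.10 M | 0.10 M |
| J | 0.10 mM | 0.10 mM | 0.10 mM |
| remark | run made earlier |  |  |
| time |  | 30 min | 10 min |

west run (percent of the E charged)

| time / min | X / % | E / % |
|---|---|---|
| 0.500 | 11.3 | 89.3 |
| 1.50 | 29.4 | 69.9 |
| 3.00 | 51.1 | 49.0 |
| 4.00 | 61.0 | 38.7 |
| 6.00 | 74.9 | 25.7 |

(each reading ± 0.5 percentage points)

- which of the two ends with the longer chains by the average number of monomer units in a chain (living and dead chains, two that joined counted as one) ("neither" if they lie within 10%) (cedar / maple / neither)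
- average number of monomer units in a chain (living and dead chains, two that joined counted as one) at the end, cedar
- average number of monomer units in a chain (living and dead chains, two that joined counted as one) at the end, maple

- the average divides the monomer in chains by the number of chains, living and dead together; two radicals that join make one chain
- the earlier runs do not show the number of chains; that part of a forecast is a guess

Cedar and maple differ in time, 30 min against 10 min, so the question is what extra time does to a chain. Length is monomer in chains divided by chains, and the west readings give the first of these. In logarithms, c_E falls at 0.238 min⁻¹ as read at 3.00 min and at 0.226 min⁻¹ as read at 6.00 min. That is nearly constant, so the loss of E looks pseudo-first-order, and with J held at the west charge I carry this constant over to the lower charge of E.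

In powers of ten, the decade time, in which c_E falls by one power of ten, is 9.67 min. Maple then runs 1.03 decades and cedar 3.10, so by my reckoning 90.7% of the E has reacted in maple and 99.9% in cedar. But the west run shows no chains. If they start at a steady rate, which is a guess, cedar holds 3.00 times maple's chains, and maple ends longer by a factor of 2.72.

The forecast names maple, with 4000 for cedar and 11000 for maple, and says “The chain count is a guess”.

The flask gives 1600 for cedar and 3230 for maple, so maple ends longer.

    J → 2 D (k = 5.40 × 10⁻⁴ s⁻¹)
    E + D → Z + X (k = 3.10 × 10⁵ M⁻¹ s⁻¹)
    E + Z → X + Z, rate k3*[Z]*[E] (k = 25000 M⁻¹ s⁻¹)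
    2 Z → G (k = 2.00 × 10⁶ M⁻¹ s⁻¹)

The main reason is the difference in time: maple carried on to cedar's time falls from 3230 to 1600. At 10.0 min, about one decade time of 9.67 min, maple has X at 89.7% and G at 2.76 × 10⁻⁵ M, whereas cedar ends with X at 99.7% and G at 6.21 × 10⁻⁵ M. A further flask, cedar with 0.40 M of E, keeps 0.28% of its E against cedar's 0.27%, that is 2.55 decades against 2.57, with G at 6.21 × 10⁻⁵ M and chains of 6410.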